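**Remark (assumption and locants):** (S)-(−)-pulegone, acrolein and isofraxidin are taken as commercial. Locants in the text follow the octahydronaphthalen-2-ol numbering of 14: C-1 gem-dimethyl carbon, C-2 carbinol, C-4a ring-fusion CH, C-5 quaternary carbon, C-6 CH(CH3), C-8=C-8a double bond.

## Retrosynthetic overview

1. The aryl neopentyl ether is cut last (Mitsunobu of diol 14 with isofraxidin). The quaternary C-5 is then simplified to a CH–CHO carbon (formaldehyde aldol from the open face, then CHO to CH3), leaving bicyclic alcohol 9.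
2. Ring A of 9 is opened at two bonds at once, C-4–C-4a and C-1–C-2: a [3+3] union of acrolein with the monocyclic alkene 6 through two consecutive Lewis-acid ene reactions.
3. Enabling feature: the homoallylic axial alcohol C-2(OH)–C-1(CH3)2–C-8a=C-8 at the junction of rings A and B is the retron of a carbonyl-ene reaction on an isopropylidene group. That isopropylidene group, with a 3-oxopropyl chain on the neighbouring ring carbon C-4a, is in turn the ene adduct of acrolein with a 1-isopropylcyclohexene.
4. Ring order: ring B comes intact from (S)-pulegone (hydroxymethylation, reductive alkene transposition), ring A is closed in the key step, and the coumarin is attached last.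

Key step: step 5

## Route

Step 1
Reactants: 1 (S)-(−)-pulegone
Product: 2 (2S,3S)-2-(hydroxymethyl)-3-methyl-6-(propan-2-ylidene)cyclohexan-1-one
Conditions: LiN(i-Pr)2, THF, −78 °C; monomeric CH2O (from cracked paraformaldehyde), −78 °C; aq. NH4Cl
Reagents that add atoms: formaldehyde, C=O
Why: Kinetic deprotonation on the α′-CH2 side gives the cross-conjugated lithium enolate, whose aldol addition to formaldehyde (hydroxymethylation) should occur anti to the neighbouring methyl group, and the still epimerisable α-centre rests in the trans-diequatorial arrangement.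

Step 2
Reactants: 2 (2S,3S)-2-(hydroxymethyl)-3-methyl-6-(propan-2-ylidene)cyclohexan-1-one
Product: 3 (2S,3S)-2-({[tert-butyl(diphenyl)silyl]oxy}methyl)-3-methyl-6-(propan-2-ylidene)cyclohexan-1-one
Conditions: t-BuPh2SiCl, imidazole, DMF, 25 °C
Reagents that add atoms: tert-butyl(chloro)diphenylsilane, CC(C)(C)[Si](Cl)(c1ccccc1)c1ccccc1
Why: Silyl ether formation at the primary alcohol stops retro-aldol and dehydration and installs the bulky, weakly Lewis-basic group that later shields one face of the ring alkene; no stereocentre is touched.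

Step 3
Reactants: 3 (2S,3S)-2-({[tert-butyl(diphenyl)silyl]oxy}methyl)-3-methyl-6-(propan-2-ylidene)cyclohexan-1-one
Product: 4 N'-[(2R,3S)-2-({[tert-butyl(diphenyl)silyl]oxy}methyl)-3-methyl-6-(propan-2-ylidene)cyclohexylidene]-4-methylbenzenesulfonohydrazide
Conditions: TsNHNH2, cat. AcOH, EtOH, 60 °C
Reagents that add atoms: 4-methylbenzenesulfonohydrazide, Cc1ccc(cc1)S(=O)(=O)NN
Why: Acid-catalysed hydrazone formation at the enone carbonyl, conjugate addition being blocked by the fully substituted β-carbon; the α-centre keeps its stable trans arrangement (the descriptor changes only through priorities).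

Step 4
Reactants: 4 N'-[(2R,3S)-2-({[tert-butyl(diphenyl)silyl]oxy}methyl)-3-methyl-6-(propan-2-ylidene)cyclohexylidene]-4-methylbenzenesulfonohydrazide
Product: 6 tert-butyl{[(1R,6S)-6-methyl-3-(propan-2-yl)cyclohex-2-en-1-yl]methoxy}diphenylsilane, via allylic diazene 5 (not isolated)
Conditions: catecholborane, CHCl3, 0 °C; then NaOAc·3H2O, 60 °C
Reagents that add atoms: none
Why: Catecholborane reduction of an α,β-unsaturated tosylhydrazone with alkene transposition: hydride adds to the C=N carbon, acetate-induced loss of sulfinate gives diazene 5, and its retro-ene 1,5-hydrogen shift with loss of N2 delivers hydrogen to the CMe2 carbon and places the double bond in the ring, leaving both ring stereocentres untouched.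

Step 5
Reactants: 6 tert-butyl{[(1R,6S)-6-methyl-3-(propan-2-yl)cyclohex-2-en-1-yl]methoxy}diphenylsilane; 7 acrolein
Product: 9 (2S,4aS,5R,6S)-5-({[tert-butyl(diphenyl)silyl]oxy}methyl)-1,1,6-trimethyl-1,2,3,4,4a,5,6,7-octahydronaphthalen-2-ol, via ene-adduct aldehyde 8 (not isolated)
Conditions: Me2AlCl (2.2 equiv), CH2Cl2, −78 → 0 °C; then 1 M HCl
Reagents that add atoms: none
Why: Me2AlCl-bound acrolein acts as enophile toward the trisubstituted ring alkene: its β-carbon bonds to the alkene CH (future C-4a) while the isopropyl methine hydrogen is transferred to the α-carbon, giving aldehyde 8 with a tetrasubstituted isopropylidene group. The aluminium-bound aldehyde of 8 then undergoes an intramolecular carbonyl-ene reaction with the tether on the central carbon of the ene unit: the carbonyl carbon bonds to the CMe2 terminus (6-endo closure of ring A through a chair-like transition state) and the ring CH2 hydrogen on the same face goes to oxygen, which moves the double bond to C-8=C-8a. The closest known reaction type is the Me2AlCl-promoted sequential ene ([3+3]) annulation of alkenes with acrolein, combined with Lewis-acid carbonyl-ene cyclisation of δ,ε-unsaturated aldehydes. C-4a should be set in the first ene event by approach anti to the allylic silyloxymethyl group, the other allylic substituent being hydrogen and the homoallylic methyl equatorial. C-2 should be set in the second event, because in the closed chair the C=O must be axial to reach the allylic hydrogen, which gives the axial alcohol trans to the ring-fusion hydrogen. The step needs hydrogen transfer from the isopropyl group rather than the ring CH2 in the first event (favoured because the isopropyl group lies syn to the vinylic hydrogen and the more substituted alkene results) and six- rather than five-membered closure in the second (favoured by attack at the less hindered CMe2 terminus).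

Step 6
Reactants: 9 (2S,4aS,5R,6S)-5-({[tert-butyl(diphenyl)silyl]oxy}methyl)-1,1,6-trimethyl-1,2,3,4,4a,5,6,7-octahydronaphthalen-2-ol
Product: 10 (2S,4aS,5R,6S)-5-(hydroxymethyl)-1,1,6-trimethyl-1,2,3,4,4a,5,6,7-octahydronaphthalen-2-ol
Conditions: n-Bu4NF, THF, 25 °C
Reagents that add atoms: none
Why: Fluoride-induced desilylation frees the primary alcohol without touching the alkene, the secondary carbinol or any stereocentre.

Step 7
Reactants: 10 (2S,4aS,5R,6S)-5-(hydroxymethyl)-1,1,6-trimethyl-1,2,3,4,4a,5,6,7-octahydronaphthalen-2-ol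
Product: 11 (1R,2S,6S,8aS)-6-hydroxy-2,5,5-trimethyl-1,2,3,5,6,7,8,8a-octahydronaphthalene-1-carbaldehyde
Conditions: TEMPO (cat.), PhI(OAc)2, CH2Cl2, 25 °C
Reagents that add atoms: none
Why: Oxoammonium-mediated oxidation is selective for the primary alcohol over the hindered axial secondary carbinol next to the gem-dimethyl carbon, and the α-centre of the aldehyde need not be preserved because it is planarised in the next step.

Step 8
Reactants: 11 (1R,2S,6S,8aS)-6-hydroxy-2,5,5-trimethyl-1,2,3,5,6,7,8,8a-octahydronaphthalene-1-carbaldehyde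
Product: 12 (1S,2S,6S,8aR)-6-hydroxy-1-(hydroxymethyl)-2,5,5-trimethyl-1,2,3,5,6,7,8,8a-octahydronaphthalene-1-carbaldehyde
Conditions: 37% aq. CH2O, K2CO3 (0.3 equiv), THF–H2O, 0 → 25 °C
Reagents that add atoms: formaldehyde, C=O
Why: Crossed aldol reaction (α-hydroxymethylation of an α-branched aldehyde) through the exocyclic enolate: formaldehyde should add to the ring carbon from the face that carries the two flanking hydrogens (on C-4a and C-6), opposite the ring A CH2 and the neighbouring methyl, so the new CH2OH ends trans to both and the formyl group cis to both.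

Step 9
Reactants: 12 (1S,2S,6S,8aR)-6-hydroxy-1-(hydroxymethyl)-2,5,5-trimethyl-1,2,3,5,6,7,8,8a-octahydronaphthalene-1-carbaldehyde
Product: 14 (2S,4aR,5R,6S)-5-(hydroxymethyl)-1,1,5,6-tetramethyl-1,2,3,4,4a,5,6,7-octahydronaphthalen-2-ol, via hydrazone 13 (not isolated)
Conditions: N2H4·H2O, EtOH, 70 °C; evaporate; KOt-Bu, DMSO, 25 °C
Reagents that add atoms: none
Why: Wolff–Kishner reduction through the preformed hydrazone (room-temperature KOt-Bu/DMSO variant) turns the neopentyl formyl group into the C-5 methyl without heating the β-hydroxy aldehyde in base and without touching the quaternary centre, the alkene or the hydroxyls.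

Step 10
Reactants: 14 (2S,4aR,5R,6S)-5-(hydroxymethyl)-1,1,5,6-tetramethyl-1,2,3,4,4a,5,6,7-octahydronaphthalen-2-ol; 15 isofraxidin
Product: 16 7-{[(1R,2S,6S,8aR)-6-hydroxy-1,2,5,5-tetramethyl-1,2,3,5,6,7,8,8a-octahydronaphthalen-1-yl]methoxy}-6,8-dimethoxy-2H-chromen-2-one (CNP0110107.1)
Conditions: n-Bu3P, 1,1'-(azodicarbonyl)dipiperidine (ADDP), toluene, 0 → 80 °C
Reagents that add atoms: none
Why: Mitsunobu etherification (azodicarboxamide and trialkylphosphine variant for hindered alcohols) with the acidic 7-hydroxycoumarin should engage only the primary alcohol, the axial secondary carbinol beside the gem-dimethyl carbon being too hindered, and no stereocentre is involved.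

## Compound list

1 | (S)-(−)-pulegone, (5S)-5-methyl-2-(propan-2-ylidene)cyclohexan-1-one | C[C@H]1CCC(=C(C)C)C(=O)C1 | starting material
2 | (2S,3S)-2-(hydroxymethyl)-3-methyl-6-(propan-2-ylidene)cyclohexan-1-one | C[C@H]1CCC(=C(C)C)C(=O)[C@@H]1CO | intermediate
3 | (2S,3S)-2-({[tert-butyl(diphenyl)silyl]oxy}methyl)-3-methyl-6-(propan-2-ylidene)cyclohexan-1-one | C[C@H]1CCC(=C(C)C)C(=O)[C@@H]1CO[Si](c1ccccc1)(c1ccccc1)C(C)(C)C | intermediate
4 | N'-[(2R,3S)-2-({[tert-butyl(diphenyl)silyl]oxy}methyl)-3-methyl-6-(propan-2-ylidene)cyclohexylidene]-4-methylbenzenesulfonohydrazide | C[C@H]1CCC(=C(C)C)C(=NNS(=O)(=O)c2ccc(C)cc2)[C@@H]1CO[Si](c1ccccc1)(c1ccccc1)C(C)(C)C | intermediate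
5 | allylic diazene from reduction of 4 (monoalkyl diazene on the former carbonyl carbon, configuration at that carbon not defined) | C[C@H]1CCC(=C(C)C)C(N=N)[C@@H]1CO[Si](c1ccccc1)(c1ccccc1)C(C)(C)C | intermediate
6 | tert-butyl{[(1R,6S)-6-methyl-3-(propan-2-yl)cyclohex-2-en-1-yl]methoxy}diphenylsilane | C[C@H]1CCC(C(C)C)=C[C@@H]1CO[Si](c1ccccc1)(c1ccccc1)C(C)(C)C | intermediate
7 | acrolein (prop-2-enal) | C=CC=O | starting material
8 | 3-[2-({[tert-butyl(diphenyl)silyl]oxy}methyl)-3-methyl-6-(propan-2-ylidene)cyclohexyl]propanal, propanal chain trans to CH2OSi and cis to CH3 (first ene adduct) | C[C@H]1CCC(=C(C)C)[C@@H](CCC=O)[C@@H]1CO[Si](c1ccccc1)(c1ccccc1)C(C)(C)C | intermediate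
9 | (2S,4aS,5R,6S)-5-({[tert-butyl(diphenyl)silyl]oxy}methyl)-1,1,6-trimethyl-1,2,3,4,4a,5,6,7-octahydronaphthalen-2-ol | CC(C)(C)[Si](c1ccccc1)(c1ccccc1)OC[C@H]1[C@@H]2CC[C@H](O)C(C)(C)C2=CC[C@@H]1C | intermediate
10 | (2S,4aS,5R,6S)-5-(hydroxymethyl)-1,1,6-trimethyl-1,2,3,4,4a,5,6,7-octahydronaphthalen-2-ol | OC[C@H]1[C@@H]2CC[C@H](O)C(C)(C)C2=CC[C@@H]1C | intermediate
11 | (1R,2S,6S,8aS)-6-hydroxy-2,5,5-trimethyl-1,2,3,5,6,7,8,8a-octahydronaphthalene-1-carbaldehyde | O=C[C@H]1[C@@H]2CC[C@H](O)C(C)(C)C2=CC[C@@H]1C | intermediate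
12 | (1S,2S,6S,8aR)-6-hydroxy-1-(hydroxymethyl)-2,5,5-trimethyl-1,2,3,5,6,7,8,8a-octahydronaphthalene-1-carbaldehyde | O=C[C@]1(CO)[C@@H]2CC[C@H](O)C(C)(C)C2=CC[C@@H]1C | intermediate
13 | hydrazone of 12 | NN=C[C@]1(CO)[C@@H]2CC[C@H](O)C(C)(C)C2=CC[C@@H]1C | intermediate
14 | (2S,4aR,5R,6S)-5-(hydroxymethyl)-1,1,5,6-tetramethyl-1,2,3,4,4a,5,6,7-octahydronaphthalen-2-ol | OC[C@@]1(C)[C@@H]2CC[C@H](O)C(C)(C)C2=CC[C@@H]1C | intermediate
15 | isofraxidin, 7-hydroxy-6,8-dimethoxy-2H-chromen-2-one | COc1cc2ccc(=O)oc2c(OC)c1O | starting material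
16 | 7-{[(1R,2S,6S,8aR)-6-hydroxy-1,2,5,5-tetramethyl-1,2,3,5,6,7,8,8a-octahydronaphthalen-1-yl]methoxy}-6,8-dimethoxy-2H-chromen-2-one | COc1cc2ccc(=O)oc2c(OC)c1OC[C@@]1(C)[C@@H]2CC[C@H](O)C(C)(C)C2=CC[C@@H]1C | target

## Step count and risks

Total step count: 10. Longest linear sequence: 10 steps (from 1).

**Step 5 (key step).** In the first ene event, hydrogen may be transferred from the ring CH2 instead of the isopropyl methine, giving an adduct that cannot close ring A. The enophile may also add to the alkene face next to the silyloxymethyl group. The fallback makes the ring-fusion C–C bond by a [3,3] shift that fixes the position of the new double bond and closes ring A in a separate step. It sets out from ketone 3. Nucleophilic epoxidation (H2O2, NaOH, MeOH) would give the epoxy ketone F1. Wharton transposition (N2H4·H2O, cat. AcOH, MeOH) would give the tertiary allylic alcohol F2. Johnson–Claisen rearrangement (MeC(OEt)3, cat. EtCO2H, 140 °C) would give the ethyl ester F3, with the isopropylidene group in place and the new chain expected anti to the silyloxymethyl group. Reduction with i-Bu2AlH (−78 °C) would give the two-carbon aldehyde F4. Wittig homologation with Ph3P=CHOMe would give the enol ether F5, and mild aqueous acid would hydrolyse it to aldehyde 8, where the fallback rejoins the route. Aldehyde 8 is then cyclised with Me2AlCl alone to 9.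

**Step 10.** Displacement at the neopentyl carbon may be so slow that the alkoxyphosphonium intermediate is diverted (alkylation of the reduced azo reagent) or the alcohol is returned. The fallback replaces redox condensation by a preformed sulfonate and sets out from 14. Selective sulfonylation of the primary hydroxyl (Tf2O, 2,6-lutidine, CH2Cl2, −78 °C) would give the neopentyl triflate F6. Displacement by the caesium salt of isofraxidin 15 (Cs2CO3, DMF, 50 °C) rejoins the route at 16.

**Step 4.** Condensation of the doubly flanked enone with the sulfonohydrazide may stay incomplete, or hydride delivery may not be followed cleanly by the diazene shift, so that the transposed alkene is not formed. The fallback uses an allylpalladium hydride transfer and sets out from 3. Luche reduction (NaBH4, CeCl3·7H2O, MeOH) would give the allylic alcohol F7. Acylation (ClCO2Me, pyridine) would give the methyl carbonate F8. Palladium-catalysed formate reduction (Pd(OAc)2, n-Bu3P, HCO2NH4, dioxane, 100 °C), in which hydride goes to the more substituted allyl terminus, rejoins the route at alkene 6.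

Further compounds
F1 | step 5 | epoxy ketone: (4S,5S)-4-({[tert-butyl(diphenyl)silyl]oxy}methyl)-2,2,5-trimethyl-1-oxaspiro[2.5]octan-4-one-type spiro-epoxide of 3 (spiro carbon configuration not defined) | C[C@H]1CCC2(OC2(C)C)C(=O)[C@@H]1CO[Si](c1ccccc1)(c1ccccc1)C(C)(C)C
F2 | step 5 | 2-[(3R,4S)-3-({[tert-butyl(diphenyl)silyl]oxy}methyl)-4-methylcyclohex-1-en-1-yl]propan-2-ol | C[C@H]1CCC(C(C)(C)O)=C[C@@H]1CO[Si](c1ccccc1)(c1ccccc1)C(C)(C)C
F3 | step 5 | ethyl 2-[2-({[tert-butyl(diphenyl)silyl]oxy}methyl)-3-methyl-6-(propan-2-ylidene)cyclohexyl]acetate, acetate chain trans to CH2OSi and cis to CH3 | C[C@H]1CCC(=C(C)C)[C@@H](CC(=O)OCC)[C@@H]1CO[Si](c1ccccc1)(c1ccccc1)C(C)(C)C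
F4 | step 5 | 2-[2-({[tert-butyl(diphenyl)silyl]oxy}methyl)-3-methyl-6-(propan-2-ylidene)cyclohexyl]acetaldehyde, same relative configuration as F3 | C[C@H]1CCC(=C(C)C)[C@@H](CC=O)[C@@H]1CO[Si](c1ccccc1)(c1ccccc1)C(C)(C)C
F5 | step 5 | methyl enol ether of 8 (3-methoxyprop-2-enyl chain, E/Z mixture), same relative configuration as F3 | C[C@H]1CCC(=C(C)C)[C@@H](CC=COC)[C@@H]1CO[Si](c1ccccc1)(c1ccccc1)C(C)(C)C
F6 | step 10 | [(1R,2S,6S,8aR)-6-hydroxy-1,2,5,5-tetramethyl-1,2,3,5,6,7,8,8a-octahydronaphthalen-1-yl]methyl trifluoromethanesulfonate | FC(F)(F)S(=O)(=O)OC[C@@]1(C)[C@@H]2CC[C@H](O)C(C)(C)C2=CC[C@@H]1C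
F7 | step 4 | (2S,3S)-2-({[tert-butyl(diphenyl)silyl]oxy}methyl)-3-methyl-6-(propan-2-ylidene)cyclohexan-1-ol (carbinol epimers) | C[C@H]1CCC(=C(C)C)C(O)[C@@H]1CO[Si](c1ccccc1)(c1ccccc1)C(C)(C)C
F8 | step 4 | methyl carbonate of F7 | C[C@H]1CCC(=C(C)C)C(OC(=O)OC)[C@@H]1CO[Si](c1ccccc1)(c1ccccc1)C(C)(C)C
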